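The resorcylate ring is assembled last. Its C1 (bearing the ester carbonyl) and C6 (bearing the side-chain CH2) are the two sp carbons of a hex-2-ynoate; C2–C5, with oxygen on C2 and C4, are the four carbons of 1-methoxy-1,3-bis(trimethylsilyloxy)butadiene. A single thermal [4+2] cycloaddition forms C1–C2 and C5–C6, closes the only carbocycle, and aromatises by loss of methanol and the silyl groups to the 6-alkyl-2,4-dihydroxybenzoate. The precursor is an open-chain ynoate that already carries all three ester links and all four chiral-pool stereocentres, with the terminal acid as benzyl ester and the diol as acetonide, so the hindered benzoate is never esterified.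

Key step: step 9

Assumption: benzyl (S)- and benzyl (R)-3-hydroxybutanoate and methyl (R)-2-(2,2-dimethyl-1,3-dioxolan-4-yl)acetate are taken as purchasable chiral-pool esters of high enantiomeric purity, so all four stereocentres are bought and none is created in the route.

Design notes:
- The terminal acid is carried as a benzyl ester and not as an acid-labile ester. Its removal is then a neutral hydrogenolysis, and the acetonide needs only aqueous acetic acid. A strong-acid finish would expose the freed 4-hydroxy group to its own ester (γ-lactonisation with loss of the end cap).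
- The doubly acylated (R)-3-hydroxybutanoic acid 12 is made from a benzyl ester, because a methyl ester could not be opened selectively beside the second ester.
- The hydroxy-ynoate 6 is made in two steps from a propiolate ester and the epoxide, which avoids a protect/carboxylate/esterify/deprotect sequence.

Step 1
Reactants: 1 propiolic acid; 2 benzyl (S)-3-hydroxybutanoate
Product: 3 (S)-4-(benzyloxy)-4-oxobutan-2-yl prop-2-ynoate
Conditions: DCC, DMAP (5 mol %), CH2Cl2, −20 → 0 °C
Reagents that add atoms: none
Why: Steglich esterification: the O-acylisourea of propiolic acid acylates the secondary hydroxyl at low temperature with only a trace of DMAP, which limits conjugate addition to the alkyne, and the C–O bond at the stereocentre of 2 is not touched.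

Step 2
Reactants: 3 (S)-4-(benzyloxy)-4-oxobutan-2-yl prop-2-ynoate; 4 (R)-propylene oxide
Product: 6 (S)-4-(benzyloxy)-4-oxobutan-2-yl (R)-5-hydroxyhex-2-ynoate, via lithium acetylide 5 (not isolated)
Conditions: LiHMDS (1.0 equiv, added to 3), THF, −78 °C; BF3·OEt2, then 4 (1.5 equiv), −78 °C; H2O quench at −78 °C
Reagents that add atoms: none
Why: Yamaguchi–Hirao alkynylation: the sp C–H of the propiolate is far more acidic than the ester α-CH2 and is removed selectively at −78 °C, and the BF3-activated epoxide is opened by the acetylide in an SN2 reaction at its CH2 carbon, so the (R) carbinol centre of 4 is carried over unchanged.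

Step 3
Reactants: 7 methyl (R)-2-(2,2-dimethyl-1,3-dioxolan-4-yl)acetate
Product: 9 (R)-2-(2,2-dimethyl-1,3-dioxolan-4-yl)acetic acid, via lithium carboxylate 8 (not isolated)
Conditions: LiOH·H2O, THF/H2O, 0 °C; then cold 1 M HCl to pH 3–4, immediate extraction
Reagents that add atoms: lithium hydroxide, [Li+].[OH-]
Why: Saponification (BAc2) of an unhindered methyl ester at 0 °C, followed by brief cold acidification, leaves the acetonide intact and cannot touch the stereocentre, which is not α to the carbonyl.

Step 4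
Reactants: 9 (R)-2-(2,2-dimethyl-1,3-dioxolan-4-yl)acetic acid; 10 benzyl (R)-3-hydroxybutanoate
Product: 11 benzyl (R)-3-({[(R)-2,2-dimethyl-1,3-dioxolan-4-yl]acetyl}oxy)butanoate
Conditions: DCC, DMAP (10 mol %), CH2Cl2, 0 °C → rt
Reagents that add atoms: none
Why: Steglich esterification of an unhindered β-alkoxy acid with a secondary alcohol, in which acylation occurs at oxygen and both stereocentres are retained.

Step 5
Reactants: 11 benzyl (R)-3-({[(R)-2,2-dimethyl-1,3-dioxolan-4-yl]acetyl}oxy)butanoate
Product: 12 (R)-3-({[(R)-2,2-dimethyl-1,3-dioxolan-4-yl]acetyl}oxy)butanoic acid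
Conditions: H2 (1 atm), 10% Pd/C, EtOAc, rt
Reagents that add atoms: none
Why: Hydrogenolysis of the benzyl ester over Pd/C in an aprotic solvent frees the acid, while the alkyl ester and the acetonide are inert.

Step 6
Reactants: 6 (S)-4-(benzyloxy)-4-oxobutan-2-yl (R)-5-hydroxyhex-2-ynoate; 12 (R)-3-({[(R)-2,2-dimethyl-1,3-dioxolan-4-yl]acetyl}oxy)butanoic acid
Product: 13 (S)-4-(benzyloxy)-4-oxobutan-2-yl (R)-5-{[(R)-3-({[(R)-2,2-dimethyl-1,3-dioxolan-4-yl]acetyl}oxy)butanoyl]oxy}hex-2-ynoate
Conditions: DCC, DMAP (10 mol %), CH2Cl2, −20 → 0 °C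
Reagents that add atoms: none
Why: Steglich esterification of the only free hydroxyl of 6 at low temperature with catalytic DMAP, chosen to hold back β-elimination in the activated acid and amine addition to the ynoate; the C5 stereocentre is retained because its C–O bond is not broken.

Step 7
Reactants: 14 methyl acetoacetate
Product: 15 methyl 3-(trimethylsilyloxy)but-2-enoate (E/Z mixture)
Conditions: TMSCl, Et3N, hexane, rt
Reagents that add atoms: chlorotrimethylsilane, C[Si](C)(C)Cl
Why: O-Silylation of the enol form of the β-keto ester with TMSCl/Et3N gives the silyl enol ether, whose double-bond geometry is of no consequence.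

Step 8
Reactants: 15 methyl 3-(trimethylsilyloxy)but-2-enoate
Product: 17 1-methoxy-1,3-bis(trimethylsilyloxy)buta-1,3-diene, via lithium dienolate 16 (not isolated)
Conditions: LDA, THF, −78 °C; then TMSCl, −78 °C → rt; used freshly prepared
Reagents that add atoms: chlorotrimethylsilane, C[Si](C)(C)Cl
Why: γ-Deprotonation by LDA gives the extended dienolate, which is silylated on oxygen to the 1,3-bis(silyloxy)diene (Chan-type diene).

Step 9
Reactants: 13 (S)-4-(benzyloxy)-4-oxobutan-2-yl (R)-5-{[(R)-3-({[(R)-2,2-dimethyl-1,3-dioxolan-4-yl]acetyl}oxy)butanoyl]oxy}hex-2-ynoate; 17 1-methoxy-1,3-bis(trimethylsilyloxy)buta-1,3-diene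
Product: 20 (S)-4-(benzyloxy)-4-oxobutan-2-yl 2-[(R)-2-{[(R)-3-({[(R)-2,2-dimethyl-1,3-dioxolan-4-yl]acetyl}oxy)butanoyl]oxy}propyl]-4,6-dihydroxybenzoate, via cyclohexa-1,4-diene cycloadduct 18 (not isolated), via aryl bis(trimethylsilyl) ether 19 (not isolated)
Conditions: 17 (3–4 equiv, in portions), toluene, 120 °C, sealed tube; then HF·pyridine, pyridine, THF, 0 °C
Reagents that add atoms: none
Why: A normal-electron-demand Diels–Alder reaction between the electron-poor ynoate and the electron-rich bis(silyloxy)diene, concerted but strongly asynchronous, is followed by aromatisation; this is the known benzannulation of 2-alkynoates with 1,3-bis(silyloxy)dienes to 6-substituted 2,4-dihydroxybenzoates, applied here to a dienophile with three further esters. The six-membered ring closes by intermolecular [4+2] cycloaddition, which forms C1–C2 and C5–C6 in one event. The only new stereocentre is the transient mixed-ketal carbon of 18, which is erased when methanol is lost, so no stereocontrol is needed and the four existing centres are remote and untouched. The selectivity required is regiochemical: the unsubstituted CH2 terminus of the diene (largest HOMO coefficient) bonds to the β-carbon of the ynoate (largest LUMO coefficient) and the ketene-acetal carbon to the α-carbon, so oxygen lands on C2 and C4 and the chain on C6. Loss of methanol from the 1,4-cyclohexadiene makes the process irreversible, and pyridine-buffered fluoride then frees both phenols without harming the acetonide, the benzyl ester or the β-acyloxy esters.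

Step 10
Reactants: 20 (S)-4-(benzyloxy)-4-oxobutan-2-yl 2-[(R)-2-{[(R)-3-({[(R)-2,2-dimethyl-1,3-dioxolan-4-yl]acetyl}oxy)butanoyl]oxy}propyl]-4,6-dihydroxybenzoate
Product: 21 (S)-4-(benzyloxy)-4-oxobutan-2-yl 2-[(R)-2-({(R)-3-{[(R)-3,4-dihydroxybutanoyl]oxy}butanoyl}oxy)propyl]-4,6-dihydroxybenzoate
Conditions: AcOH/H2O/THF (4:1:1), rt, stopped at full conversion
Reagents that add atoms: none
Why: Acid-catalysed hydrolysis of the terminal isopropylidene acetal in aqueous acetic acid is expected to be much faster than acid-catalysed transesterification, so the esters, including the one that the freed 4-hydroxy group could attack to form a γ-lactone, should survive, and no C–O bond at a stereocentre is broken.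

Step 11
Reactants: 21 (S)-4-(benzyloxy)-4-oxobutan-2-yl 2-[(R)-2-({(R)-3-{[(R)-3,4-dihydroxybutanoyl]oxy}butanoyl}oxy)propyl]-4,6-dihydroxybenzoate
Product: 22 target
Conditions: H2 (1 atm), 10% Pd/C, EtOAc, rt
Reagents that add atoms: none
Why: Hydrogenolysis of the benzyl ester under neutral conditions releases the acid; the resorcinol ring, the homobenzylic (not benzylic) acyloxy group and the free diol are inert, so nothing can lactonise or eliminate.

Compound list
1 | propiolic acid | C#CC(=O)O | starting material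
2 | benzyl (S)-3-hydroxybutanoate | C[C@H](O)CC(=O)OCc1ccccc1 | starting material
3 | (S)-4-(benzyloxy)-4-oxobutan-2-yl prop-2-ynoate | C#CC(=O)O[C@@H](C)CC(=O)OCc1ccccc1 | intermediate
4 | (R)-propylene oxide | C[C@@H]1CO1 | starting material
5 | lithium acetylide of 3 | [Li]C#CC(=O)O[C@@H](C)CC(=O)OCc1ccccc1 | intermediate
6 | (S)-4-(benzyloxy)-4-oxobutan-2-yl (R)-5-hydroxyhex-2-ynoate | C[C@@H](O)CC#CC(=O)O[C@@H](C)CC(=O)OCc1ccccc1 | intermediate
7 | methyl (R)-2-(2,2-dimethyl-1,3-dioxolan-4-yl)acetate | COC(=O)C[C@@H]1COC(C)(C)O1 | starting material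
8 | lithium (R)-2-(2,2-dimethyl-1,3-dioxolan-4-yl)acetate | [Li+].[O-]C(=O)C[C@@H]1COC(C)(C)O1 | intermediate
9 | (R)-2-(2,2-dimethyl-1,3-dioxolan-4-yl)acetic acid | OC(=O)C[C@@H]1COC(C)(C)O1 | intermediate
10 | benzyl (R)-3-hydroxybutanoate | C[C@@H](O)CC(=O)OCc1ccccc1 | starting material
11 | benzyl (R)-3-({[(R)-2,2-dimethyl-1,3-dioxolan-4-yl]acetyl}oxy)butanoate | C[C@H](CC(=O)OCc1ccccc1)OC(=O)C[C@@H]1COC(C)(C)O1 | intermediate
12 | (R)-3-({[(R)-2,2-dimethyl-1,3-dioxolan-4-yl]acetyl}oxy)butanoic acid | C[C@H](CC(=O)O)OC(=O)C[C@@H]1COC(C)(C)O1 | intermediate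
13 | (S)-4-(benzyloxy)-4-oxobutan-2-yl (R)-5-{[(R)-3-({[(R)-2,2-dimethyl-1,3-dioxolan-4-yl]acetyl}oxy)butanoyl]oxy}hex-2-ynoate | C[C@H](CC(=O)O[C@H](C)CC#CC(=O)O[C@@H](C)CC(=O)OCc1ccccc1)OC(=O)C[C@@H]1COC(C)(C)O1 | intermediate
14 | methyl acetoacetate | COC(=O)CC(C)=O | starting material
15 | methyl 3-(trimethylsilyloxy)but-2-enoate (E/Z mixture, geometry not defined) | COC(=O)C=C(C)O[Si](C)(C)C | intermediate
16 | lithium 1-methoxy-3-(trimethylsilyloxy)buta-1,3-dien-1-olate | [Li+].COC([O-])=CC(=C)O[Si](C)(C)C | intermediate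
17 | 1-methoxy-1,3-bis(trimethylsilyloxy)buta-1,3-diene | COC(O[Si](C)(C)C)=CC(=C)O[Si](C)(C)C | intermediate
18 | (S)-4-(benzyloxy)-4-oxobutan-2-yl 6-methoxy-4,6-bis(trimethylsilyloxy)cyclohexa-1,4-diene-1-carboxylate carrying at C2 the (R)-2-(acyloxy)propyl chain of 13 (both epimers at C6) | C[C@H](CC(=O)O[C@H](C)CC1=C(C(=O)O[C@@H](C)CC(=O)OCc2ccccc2)C(OC)(O[Si](C)(C)C)C=C(O[Si](C)(C)C)C1)OC(=O)C[C@@H]1COC(C)(C)O1 | intermediate
19 | 2,4-bis(trimethylsilyl) ether of 20 | C[C@H](CC(=O)O[C@H](C)Cc1cc(O[Si](C)(C)C)cc(O[Si](C)(C)C)c1C(=O)O[C@@H](C)CC(=O)OCc2ccccc2)OC(=O)C[C@@H]1COC(C)(C)O1 | intermediate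
20 | (S)-4-(benzyloxy)-4-oxobutan-2-yl 2-[(R)-2-{[(R)-3-({[(R)-2,2-dimethyl-1,3-dioxolan-4-yl]acetyl}oxy)butanoyl]oxy}propyl]-4,6-dihydroxybenzoate | C[C@H](CC(=O)O[C@H](C)Cc1cc(O)cc(O)c1C(=O)O[C@@H](C)CC(=O)OCc2ccccc2)OC(=O)C[C@@H]1COC(C)(C)O1 | intermediate
21 | (S)-4-(benzyloxy)-4-oxobutan-2-yl 2-[(R)-2-({(R)-3-{[(R)-3,4-dihydroxybutanoyl]oxy}butanoyl}oxy)propyl]-4,6-dihydroxybenzoate | C[C@H](CC(=O)O[C@H](C)Cc1cc(O)cc(O)c1C(=O)O[C@@H](C)CC(=O)OCc2ccccc2)OC(=O)C[C@@H](O)CO | intermediate
22 | (S)-3-({2-[(R)-2-({(R)-3-{[(R)-3,4-dihydroxybutanoyl]oxy}butanoyl}oxy)propyl]-4,6-dihydroxybenzoyl}oxy)butanoic acid | C[C@H](CC(=O)O[C@H](C)Cc1cc(O)cc(O)c1C(=O)O[C@@H](C)CC(=O)O)OC(=O)C[C@@H](O)CO | target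

Total step count: 11.
Longest linear sequence: 7 steps (steps 3, 4, 5, 6, 9, 10, 11, from 7 to 22).

Steps most likely to fail

1. Step 9. Thermal decay and adventitious protodesilylation of the acyclic diene may outrun cycloaddition to the β-alkylated ynoate, or aromatisation may take the wrong course (loss of silanol in place of methanol). The fallback sets out from 13 and uses a cyclic, thermally robust diene whose aromatisation is a cycloreversion. Dimedone is bis-silylated (TMSOTf, Et3N) to 5,5-dimethyl-1,3-bis(trimethylsilyloxy)cyclohexa-1,3-diene F1. Heating 13 with F1 neat at 140–160 °C should give the bicyclo[2.2.2]octa-2,5-diene cycloadduct F2, which expels 2-methylpropene in a retro-Diels–Alder reaction. This gives the aryl bis(trimethylsilyl) ether 19, and the fluoride treatment of step 9 brings the route back at 20. The same polarity match (the CH terminus of the diene to the β-carbon of the ynoate) should give the same regiochemistry.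

2. Step 2. Deprotonation α to the benzyl ester with expulsion of the propiolate, or decay of the lithiated propiolate before the epoxide is opened, would consume 3. The fallback sets out from 4 and never generates a carbanion in the presence of an ester. Lithium acetylide–ethylenediamine complex in DMSO opens the epoxide to (R)-pent-4-yn-2-ol F3. TBSCl/imidazole gives (R)-tert-butyldimethyl(pent-4-yn-2-yloxy)silane F4. n-BuLi then CO2 gives (R)-5-[(tert-butyldimethylsilyl)oxy]hex-2-ynoic acid F5. Carbodiimide esterification with 2 gives (S)-4-(benzyloxy)-4-oxobutan-2-yl (R)-5-[(tert-butyldimethylsilyl)oxy]hex-2-ynoate F6. HF·pyridine removes the silyl group and brings the route back at 6.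

3. Step 6. β-Elimination in the activated β-acyloxy acid (crotonate formation with loss of the cap) and consumption of the ynoate by the nucleophilic catalyst would lower the yield of the coupling. The fallback sets out from 10 and 6 and grows the chain one residue at a time, so the activated acid carries a silyloxy group, a poor leaving group, at its β-carbon. TBSCl/imidazole converts 10 into benzyl (R)-3-[(tert-butyldimethylsilyl)oxy]butanoate F7, and hydrogenolysis gives (R)-3-[(tert-butyldimethylsilyl)oxy]butanoic acid F8. Carbodiimide esterification of 6 with F8 gives (S)-4-(benzyloxy)-4-oxobutan-2-yl (R)-5-({(R)-3-[(tert-butyldimethylsilyl)oxy]butanoyl}oxy)hex-2-ynoate F9. HF·pyridine gives (S)-4-(benzyloxy)-4-oxobutan-2-yl (R)-5-{[(R)-3-hydroxybutanoyl]oxy}hex-2-ynoate F10. Esterification of F10 with 9 brings the route back at 13.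

Further compounds
F1 | step 9 | 5,5-dimethyl-1,3-bis(trimethylsilyloxy)cyclohexa-1,3-diene | C[Si](C)(C)OC1=CC(O[Si](C)(C)C)=CC(C)(C)C1
F2 | step 9 | bicyclo[2.2.2]octa-2,5-diene cycloadduct of 13 and F1 (both bridgehead diastereomers) | C[C@H](CC(=O)O[C@H](C)CC1=C(C(=O)O[C@@H](C)CC(=O)OCc2ccccc2)C2(O[Si](C)(C)C)C=C(O[Si](C)(C)C)C1C(C)(C)C2)OC(=O)C[C@@H]1COC(C)(C)O1
F3 | step 2 | (R)-pent-4-yn-2-ol | C[C@@H](O)CC#C
F4 | step 2 | (R)-tert-butyldimethyl(pent-4-yn-2-yloxy)silane | C[C@H](CC#C)O[Si](C)(C)C(C)(C)C
F5 | step 2 | (R)-5-[(tert-butyldimethylsilyl)oxy]hex-2-ynoic acid | C[C@H](CC#CC(=O)O)O[Si](C)(C)C(C)(C)C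
F6 | step 2 | (S)-4-(benzyloxy)-4-oxobutan-2-yl (R)-5-[(tert-butyldimethylsilyl)oxy]hex-2-ynoate | C[C@H](CC#CC(=O)O[C@@H](C)CC(=O)OCc1ccccc1)O[Si](C)(C)C(C)(C)C
F7 | step 6 | benzyl (R)-3-[(tert-butyldimethylsilyl)oxy]butanoate | C[C@H](CC(=O)OCc1ccccc1)O[Si](C)(C)C(C)(C)C
F8 | step 6 | (R)-3-[(tert-butyldimethylsilyl)oxy]butanoic acid | C[C@H](CC(=O)O)O[Si](C)(C)C(C)(C)C
F9 | step 6 | (S)-4-(benzyloxy)-4-oxobutan-2-yl (R)-5-({(R)-3-[(tert-butyldimethylsilyl)oxy]butanoyl}oxy)hex-2-ynoate | C[C@H](CC(=O)O[C@H](C)CC#CC(=O)O[C@@H](C)CC(=O)OCc1ccccc1)O[Si](C)(C)C(C)(C)C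
F10 | step 6 | (S)-4-(benzyloxy)-4-oxobutan-2-yl (R)-5-{[(R)-3-hydroxybutanoyl]oxy}hex-2-ynoate | C[C@@H](O)CC(=O)O[C@H](C)CC#CC(=O)O[C@@H](C)CC(=O)OCc1ccccc1
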